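## Retrosynthetic overview

1. The chromene ring is the only ring and is formed last: the C2–O1 bond is closed by a catalytic enantioselective isomerisation of prenylquinone **16** (tautomerisation to a vinyl o-quinone methide, then oxa-6π closure), which sets the single stereocentre (2S).
2. Quinone **16** comes from the 1,4-dimethoxyarene **15** by oxidative demethylation.
3. The C35 chain is cut at the bis-allylic CH2–CH2 bond next to the hydroxymethyl olefin: allylic bromide **7** plus hydroxy sulfone **12** (sulfone alkylation, then Pd/hydride desulfonylation).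
4. **12** comes from (E)-β-farnesene by Pd-catalysed 1,4-chloroacetoxylation, which fixes the (E)-olefin and the oxygenated carbon; then Cl→OH and OAc→SO2Ph.
5. **7** comes from geranylgeraniol and 1,4-dimethoxybenzene (aryl allylation), terminal SeO2 oxidation and Appel bromination.

Assumption: the target descriptor is read as (2S) with the hydroxymethyl olefin (E) (CH2OH trans to the chain leading to the chromene); commercial (2E,6E,10E)-geranylgeraniol and (E)-β-farnesene are used as geometrically pure feedstocks.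

## Route

Step 1
Reactants: 1 (2E,6E,10E)-geranylgeraniol
Product: 2 (2E,6E,10E)-geranylgeranyl bromide
Conditions: PBr3 (0.4 equiv), Et2O, −10 °C, 30 min; used crude
Reagents that add atoms: phosphorus tribromide, BrP(Br)Br
Why: SN2 bromination of a primary allylic alcohol with PBr3 at low temperature proceeds without allylic transposition or loss of olefin geometry.

Step 2
Reactants: 3 1,4-dimethoxybenzene; 2 geranylgeranyl bromide
Product: 5 2-[(2E,6E,10E)-geranylgeranyl]-1,4-dimethoxybenzene, via 2-lithio-1,4-dimethoxybenzene 4 (not isolated)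
Conditions: nBuLi, TMEDA, THF, 0 °C; CuBr·SMe2 (10 mol %), then 2, −78 → 0 °C
Reagents that add atoms: none
Why: Directed ortho-lithiation followed by copper-catalysed SN2 allylation; the γ,γ-disubstituted allyl bromide reacts at the primary carbon, so the 2E olefin is retained.

Step 3
Reactants: 5 2-geranylgeranyl-1,4-dimethoxybenzene
Product: 6 (2E,6E,10E,14E)-16-(2,5-dimethoxyphenyl)-2,6,10,14-tetramethylhexadeca-2,6,10,14-tetraen-1-ol
Conditions: SeO2 (0.3 equiv), tBuOOH (3 equiv), salicylic acid (0.1 equiv), CH2Cl2, 0 °C → rt, run to partial conversion, 5 recycled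
Reagents that add atoms: selenium dioxide (catalytic oxygen-transfer agent), O=[Se]=O; tert-butyl hydroperoxide (terminal oxygen source), CC(C)(C)OO
Why: Sharpless–Umbreit allylic oxidation (ene reaction, then [2,3]-shift) attacks the most accessible terminal isopropylidene and oxidises only its (E)-methyl group, giving the (E)-allylic alcohol.

Step 4
Reactants: 6 ω-allylic alcohol
Product: 7 2-[(2E,6E,10E,14E)-16-bromo-3,7,11,15-tetramethylhexadeca-2,6,10,14-tetraen-1-yl]-1,4-dimethoxybenzene
Conditions: CBr4, PPh3, CH2Cl2, −20 → 0 °C; used at once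
Reagents that add atoms: carbon tetrabromide, BrC(Br)(Br)Br
Why: Appel reaction under neutral conditions converts the primary allylic alcohol into the bromide by SN2 without touching the polyene or the electron-rich arene.

Step 5
Reactants: 8 (E)-β-farnesene
Product: 9 (2E,6E)-3-(chloromethyl)-7,11-dimethyldodeca-2,6,10-trien-1-yl acetate
Conditions: Pd(OAc)2 (5 mol %), p-benzoquinone (2 equiv), LiCl (2 equiv), LiOAc (2 equiv), AcOH–pentane, 25 °C, slow addition of 8
Reagents that add atoms: lithium chloride, [Li+].[Cl-]; acetic acid (with LiOAc as buffer), CC(=O)O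
Why: Bäckvall Pd(II)/benzoquinone 1,4-chloroacetoxylation is selective for the conjugated diene; by analogy with isoprene, acetate attacks the unsubstituted vinyl terminus and chloride the CH2 terminus of the resulting π-allyl, and the s-trans diene gives the (E)-olefin (minor Z isomer removed at 12).

Step 6
Reactants: 9 chloro acetate
Product: 11 (2E,6E)-3-(hydroxymethyl)-7,11-dimethyldodeca-2,6,10-trien-1-yl acetate, via allylic formate 10 (not isolated)
Conditions: HCO2Na, Bu4NBr (cat.), DMF, 40 °C; then NaHCO3 (cat.), MeOH, rt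
Reagents that add atoms: sodium formate, [Na+].[O-]C=O
Why: SN2 displacement of the primary allylic chloride by formate, then chemoselective methanolysis of the formate, which is far more labile than the acetate; the two oxygens are trans across the olefin, so no acyl migration is possible.

Step 7
Reactants: 11 hydroxy acetate
Product: 12 (2E,6E)-7,11-dimethyl-2-[2-(phenylsulfonyl)ethylidene]dodeca-6,10-dien-1-ol
Conditions: PhSO2Na (1.5 equiv), Pd(PPh3)4 (3 mol %), THF–MeOH, rt
Reagents that add atoms: sodium benzenesulfinate, [Na+].[O-]S(=O)c1ccccc1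
Why: Tsuji–Trost sulfonylation: only the acetate ionises, sulfinate attacks the unsubstituted allyl terminus, and the fully substituted terminus cannot undergo syn/anti exchange, so the olefin geometry is kept.

Step 8
Reactants: 12 hydroxy sulfone; 7 allylic bromide
Product: 14 coupled hydroxy sulfone (12 alkylated at the sulfonyl carbon by 7; epimer mixture at that carbon), via dilithiated sulfone 13 (not isolated)
Conditions: nBuLi (2.2 equiv), THF–DMPU, −78 °C; then 7, −78 → −30 °C
Reagents that add atoms: none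
Why: Biellmann/Julia-type α-alkylation of a lithiated allylic sulfone with an allylic bromide; the alkoxide of the dianion is a non-leaving group, so no vinylogous elimination occurs, and the new stereocentre is irrelevant because it is removed in step 9.

Step 9
Reactants: 14 coupled hydroxy sulfone
Product: 15 (2E,6E)-2-[(4E,8E,12E,16E)-18-(2,5-dimethoxyphenyl)-4,8,12,16-tetramethyloctadeca-4,8,12,16-tetraen-1-ylidene]-7,11-dimethyldodeca-6,10-dien-1-ol
Conditions: LiEt3BH (5 equiv), Pd(dppp)Cl2 (5 mol %), THF, 0 °C → rt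
Reagents that add atoms: none
Why: Pd-catalysed reductive desulfonylation of an allylic sulfone (Inomata–Kotake): hydride is delivered to the secondary terminus of the π-allyl rather than the fully substituted one, so the trisubstituted (E)-olefin stays in place.

Step 10
Reactants: 15 dimethoxyarene
Product: 16 2-[(2E,6E,10E,14E,18E,22E)-19-(hydroxymethyl)-3,7,11,15,23,27-hexamethyloctacosa-2,6,10,14,18,22,26-heptaen-1-yl]-1,4-benzoquinone
Conditions: (NH4)2Ce(NO3)6 (2.5 equiv), MeCN–H2O, 0 °C, 15 min
Reagents that add atoms: water, O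
Why: CAN oxidative demethylation of a 1,4-dimethoxyarene to the p-quinone is fast at 0 °C and is tolerated by isolated trisubstituted olefins and the primary allylic alcohol.

Step 11
Reactants: 16 prenylquinone
Product: 18 (2S)-2-[(3E,7E,11E,15E,19E)-16-(hydroxymethyl)-4,8,12,20,24-pentamethylpentacosa-3,7,11,15,19,23-hexaen-1-yl]-2-methyl-2H-chromen-6-ol, via vinyl o-quinone methide 17 (not isolated)
Conditions: quinidine- or quinine-derived 9-amino(9-deoxy)-epi-cinchona 3,5-bis(trifluoromethyl)phenyl squaramide (10 mol %; pseudoenantiomer chosen for the 2S configuration of 18), toluene (0.02 M), 4 Å MS, 0 °C → rt, dark, Ar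
Reagents that add atoms: none
Why: Proposed new method: the quinuclidine nitrogen removes the doubly allylic C1'–H of 16 (the vinylogous enolisation that achiral amines such as pyridine or Et3N are known to effect) and returns the proton to O4, so that o-quinone methide 17 is formed hydrogen-bonded to the catalyst at both oxygens (quinuclidine at O4–H, squaramide N–H pair at C1=O); the thermally allowed disrotatory oxa-6π closure then proceeds from a helical s-cis dienone whose C3'(Me)(chain) terminus can reach O1 only from the face not covered by the aryl-squaramide wall, and because the (E)-geometry of the C2'=C3' olefin is carried over from 16, choosing one helix fixes one configuration at the new quaternary C2, (S), with the quinidine or the pseudoenantiomeric quinine series assigned by one analytical run; the closest known reaction types are the racemic amine-mediated quinone-to-chromenol isomerisation of prenylquinones, bifunctional hydrogen-bond/base-catalysed asymmetric reactions of in situ generated o-quinone methides, and catalytic asymmetric 6π electrocyclisations.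

## Compound list

1 | (2E,6E,10E)-3,7,11,15-tetramethylhexadeca-2,6,10,14-tetraen-1-ol (geranylgeraniol) | CC(C)=CCC/C(C)=C/CC/C(C)=C/CC/C(C)=C/CO | starting material
2 | (2E,6E,10E)-geranylgeranyl bromide | CC(C)=CCC/C(C)=C/CC/C(C)=C/CC/C(C)=C/CBr | intermediate
3 | 1,4-dimethoxybenzene | COc1ccc(OC)cc1 | starting material
4 | (2,5-dimethoxyphenyl)lithium | [Li]c1cc(OC)ccc1OC | intermediate (not isolated)
5 | 1,4-dimethoxy-2-[(2E,6E,10E)-3,7,11,15-tetramethylhexadeca-2,6,10,14-tetraen-1-yl]benzene | CC(C)=CCC/C(C)=C/CC/C(C)=C/CC/C(C)=C/Cc1cc(OC)ccc1OC | intermediate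
6 | (2E,6E,10E,14E)-16-(2,5-dimethoxyphenyl)-2,6,10,14-tetramethylhexadeca-2,6,10,14-tetraen-1-ol | OC/C(C)=C/CC/C(C)=C/CC/C(C)=C/CC/C(C)=C/Cc1cc(OC)ccc1OC | intermediate
7 | 2-[(2E,6E,10E,14E)-16-bromo-3,7,11,15-tetramethylhexadeca-2,6,10,14-tetraen-1-yl]-1,4-dimethoxybenzene | BrC/C(C)=C/CC/C(C)=C/CC/C(C)=C/CC/C(C)=C/Cc1cc(OC)ccc1OC | intermediate
8 | (6E)-7,11-dimethyl-3-methylidenedodeca-1,6,10-triene ((E)-β-farnesene) | CC(C)=CCC/C(C)=C/CCC(=C)C=C | starting material
9 | (2E,6E)-3-(chloromethyl)-7,11-dimethyldodeca-2,6,10-trien-1-yl acetate | CC(C)=CCC/C(C)=C/CC/C(CCl)=C\COC(C)=O | intermediate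
10 | (2E,6E)-3-[(formyloxy)methyl]-7,11-dimethyldodeca-2,6,10-trien-1-yl acetate | CC(C)=CCC/C(C)=C/CC/C(COC=O)=C\COC(C)=O | intermediate (not isolated)
11 | (2E,6E)-3-(hydroxymethyl)-7,11-dimethyldodeca-2,6,10-trien-1-yl acetate | CC(C)=CCC/C(C)=C/CC/C(CO)=C\COC(C)=O | intermediate
12 | (2E,6E)-7,11-dimethyl-2-[2-(phenylsulfonyl)ethylidene]dodeca-6,10-dien-1-ol | CC(C)=CCC/C(C)=C/CC/C(CO)=C\CS(=O)(=O)c1ccccc1 | intermediate
13 | dilithio derivative of 12 (lithium alkoxide and α-sulfonyl allyllithium) | CC(C)=CCC/C(C)=C/CC/C(CO[Li])=C\C([Li])S(=O)(=O)c1ccccc1 | intermediate (not isolated)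
14 | (2E,6E)-2-[(4E,8E,12E,16E)-18-(2,5-dimethoxyphenyl)-4,8,12,16-tetramethyl-2-(phenylsulfonyl)octadeca-4,8,12,16-tetraen-1-ylidene]-7,11-dimethyldodeca-6,10-dien-1-ol, both epimers at the sulfonyl carbon | CC(C)=CCC/C(C)=C/CC/C(CO)=C\C(C/C(C)=C/CC/C(C)=C/CC/C(C)=C/CC/C(C)=C/Cc1cc(OC)ccc1OC)S(=O)(=O)c1ccccc1 | intermediate
15 | (2E,6E)-2-[(4E,8E,12E,16E)-18-(2,5-dimethoxyphenyl)-4,8,12,16-tetramethyloctadeca-4,8,12,16-tetraen-1-ylidene]-7,11-dimethyldodeca-6,10-dien-1-ol | CC(C)=CCC/C(C)=C/CC/C(CO)=C\CC/C(C)=C/CC/C(C)=C/CC/C(C)=C/CC/C(C)=C/Cc1cc(OC)ccc1OC | intermediate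
16 | 2-[(2E,6E,10E,14E,18E,22E)-19-(hydroxymethyl)-3,7,11,15,23,27-hexamethyloctacosa-2,6,10,14,18,22,26-heptaen-1-yl]cyclohexa-2,5-diene-1,4-dione | CC(C)=CCC/C(C)=C/CC/C(CO)=C\CC/C(C)=C/CC/C(C)=C/CC/C(C)=C/CC/C(C)=C/CC1=CC(=O)C=CC1=O | intermediate
17 | 4-hydroxy-6-alkylidenecyclohexa-2,4-dien-1-one (vinyl o-quinone methide of 16; exocyclic olefin Z, vinyl group syn to C=O; all chain olefins as in 16) | CC(C)=CCC/C(C)=C/CC/C(CO)=C\CC/C(C)=C/CC/C(C)=C/CC/C(C)=C/CC/C(C)=C/C=C1/C=C(O)C=CC1=O | intermediate (not isolated)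
18 | (2S)-2-[(3E,7E,11E,15E,19E)-16-(hydroxymethyl)-4,8,12,20,24-pentamethylpentacosa-3,7,11,15,19,23-hexaen-1-yl]-2-methyl-2H-chromen-6-ol | CC(C)=CCC/C(C)=C/CC/C(=C\CC/C(C)=C/CC/C(C)=C/CC/C(C)=C/CC[C@@]1(C)C=Cc2cc(O)ccc2O1)CO | target

## Step count and risk

Total steps: 11. Longest linear sequence: 8 (steps 1–4, then 8–11); the farnesene branch (steps 5–7) is convergent.

The three steps most likely to fail, with fallbacks:

**Step 11 (the proposed enantioselective isomerisation).** The risks are low enantioselectivity (the stereocentre forms in a fast pericyclic step and differs only in methyl versus chain) and amine-promoted side reactions of the unsubstituted quinone. The fallback sets out from 16 and returns at 18. Quinone 16 is isomerised with pyridine (or Et3N in CH2Cl2) at rt to 60 °C, the established racemic prenylquinone-to-chromenol reaction, to give the racemic chromenol F1. F1 is then resolved by preparative chiral-phase SFC on an amylose carbamate column to deliver 18.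

**Step 5 (1,4-chloroacetoxylation of β-farnesene).** The regiochemistry and E/Z ratio are extrapolated from isoprene, and Diels–Alder addition of the diene to benzoquinone competes. The fallback sets out from 7 and returns at 15, replacing steps 5–9 by carbonyl chemistry. Bromide 7 is alkylated with lithioacetonitrile (THF, −78 °C) to give the nitrile F2, which DIBAL-H reduces to the aldehyde F3. Ethyl (4E)-5,9-dimethyldeca-4,8-dienoate F4 is made from geranyl bromide and the lithium enolate of ethyl acetate. Its LDA enolate adds to F3 to give the β-hydroxy ester F5. Mesylation (MsCl, Et3N) gives the mesylate F6, and E1cB elimination with DBU gives the thermodynamically favoured (E)-2-alkylidene ester F7 (ester trans to the β-substituent). DIBAL-H reduction of F7 gives 15.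

**Step 3 (terminal SeO2 oxidation).** Selectivity among five trisubstituted olefins is modest, and over-oxidation to the enal occurs. The fallback sets out from 5 and returns at 6 by the van Tamelen terminal-selective sequence. NBS in aqueous THF at 0 °C gives the terminal bromohydrin F8, and K2CO3 in MeOH closes it to the terminal epoxide F9. Periodic acid cleaves F9 to the trisnor aldehyde F10. A stabilised Wittig reaction with Ph3P=C(CH3)CO2Et gives the (E)-enoate F11, and DIBAL-H reduction gives 6.

## Further compounds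

F1 | step 11 | racemic 2-[(3E,7E,11E,15E,19E)-16-(hydroxymethyl)-4,8,12,20,24-pentamethylpentacosa-3,7,11,15,19,23-hexaen-1-yl]-2-methyl-2H-chromen-6-ol | CC(C)=CCC/C(C)=C/CC/C(=C\CC/C(C)=C/CC/C(C)=C/CC/C(C)=C/CCC1(C)C=Cc2cc(O)ccc2O1)CO
F2 | step 5 | (4E,8E,12E,16E)-18-(2,5-dimethoxyphenyl)-4,8,12,16-tetramethyloctadeca-4,8,12,16-tetraenenitrile | N#CCC/C(C)=C/CC/C(C)=C/CC/C(C)=C/CC/C(C)=C/Cc1cc(OC)ccc1OC
F3 | step 5 | (4E,8E,12E,16E)-18-(2,5-dimethoxyphenyl)-4,8,12,16-tetramethyloctadeca-4,8,12,16-tetraenal | O=CCC/C(C)=C/CC/C(C)=C/CC/C(C)=C/CC/C(C)=C/Cc1cc(OC)ccc1OC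
F4 | step 5 | ethyl (4E)-5,9-dimethyldeca-4,8-dienoate | CCOC(=O)CC/C=C(\C)CCC=C(C)C
F5 | step 5 | ethyl (6E,10E,14E,18E)-20-(2,5-dimethoxyphenyl)-2-[(3E)-4,8-dimethylnona-3,7-dien-1-yl]-3-hydroxy-6,10,14,18-tetramethylicosa-6,10,14,18-tetraenoate (diastereomer mixture) | CCOC(=O)C(CC/C=C(\C)CCC=C(C)C)C(O)CC/C(C)=C/CC/C(C)=C/CC/C(C)=C/CC/C(C)=C/Cc1cc(OC)ccc1OC
F6 | step 5 | 3-methanesulfonate of F5 (diastereomer mixture) | CCOC(=O)C(CC/C=C(\C)CCC=C(C)C)C(OS(C)(=O)=O)CC/C(C)=C/CC/C(C)=C/CC/C(C)=C/CC/C(C)=C/Cc1cc(OC)ccc1OC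
F7 | step 5 | ethyl (2E,6E,10E,14E,18E)-20-(2,5-dimethoxyphenyl)-2-[(3E)-4,8-dimethylnona-3,7-dien-1-yl]-6,10,14,18-tetramethylicosa-2,6,10,14,18-pentaenoate | CCOC(=O)/C(CC/C=C(\C)CCC=C(C)C)=C/CC/C(C)=C/CC/C(C)=C/CC/C(C)=C/CC/C(C)=C/Cc1cc(OC)ccc1OC
F8 | step 3 | (6E,10E,14E)-3-bromo-16-(2,5-dimethoxyphenyl)-2,6,10,14-tetramethylhexadeca-6,10,14-trien-2-ol (racemic) | CC(C)(O)C(Br)CC/C(C)=C/CC/C(C)=C/CC/C(C)=C/Cc1cc(OC)ccc1OC
F9 | step 3 | 2-[(2E,6E,10E)-13-(3,3-dimethyloxiran-2-yl)-3,7,11-trimethyltrideca-2,6,10-trien-1-yl]-1,4-dimethoxybenzene (racemic) | CC1(C)OC1CC/C(C)=C/CC/C(C)=C/CC/C(C)=C/Cc1cc(OC)ccc1OC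
F10 | step 3 | (4E,8E,12E)-14-(2,5-dimethoxyphenyl)-4,8,12-trimethyltetradeca-4,8,12-trienal | O=CCC/C(C)=C/CC/C(C)=C/CC/C(C)=C/Cc1cc(OC)ccc1OC
F11 | step 3 | ethyl (2E,6E,10E,14E)-16-(2,5-dimethoxyphenyl)-2,6,10,14-tetramethylhexadeca-2,6,10,14-tetraenoate | CCOC(=O)/C(C)=C/CC/C(C)=C/CC/C(C)=C/CC/C(C)=C/Cc1cc(OC)ccc1OC
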